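**Retrosynthetic overview**

1. Each chain (C1′ = vinyl CH2, C3′ = quaternary carbon) has a C5′H2–C6′H= bond to an (E)-trisubstituted alkene. Beyond it the tails on ring A (the 3-aryloxycatechol ring, C3′ para to the middle oxygen) and ring B (the 2-aryloxyphenol ring, C3′ ortho to OH) are the same C9 unit. Both C5′–C6′ bonds are cut at once, giving a tris-silylated diaryl ether diacid (each C3′ bearing methyl, vinyl and CH2CH2CO2H) and two molecules of (E)-1-iodo-2,6-dimethylhepta-1,5-diene per molecule of diacid.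
2. Each CH2CH2CO2H arm is traced to a homoprenyl group (epoxidation, periodic acid cleavage, Pinnick oxidation) after the MOM ethers needed for the organometallic steps have been exchanged for TBS ethers.
3. The two C3′ centres come from two successive copper-catalysed enantioselective SN2′ arylations of geranyl diethyl phosphate, first by ring B (through its iodide, S centre), then by ring A (through its bromide, R centre), with antipodal carbene ligands.
4. The bromo-iodo diaryl ether comes from SNAr of a ring A phenol on 2-fluoro-6-iodobenzaldehyde followed by Dakin oxidation. The ring A phenol comes from 5-bromo-2,3-dihydroxybenzaldehyde (MOM protection, Dakin oxidation). The iodide comes from 6-methylhept-5-en-2-one (alkyne formation, zirconium-catalysed carboalumination–iodination).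
5. No ring is formed in the route; rings A and B are bought and joined through the ether oxygen in step 3.

Key step: step 16

Abbreviations: MOM = methoxymethyl; TBS = tert-butyldimethylsilyl; mCPBA = 3-chloroperbenzoic acid; DIC = N,N′-diisopropylcarbodiimide; NHC-S = (4S,5S)-1-mesityl-4,5-diphenyl-3-(2-sulfonatophenyl)imidazolidin-2-ylidene, NHC-R = its (4R,5R) antipode, used as the silver complexes [(NHC-S)Ag]2 and [(NHC-R)Ag]2.

Remark (assumption): [(NHC-R)Ag]2/CuCl2·2H2O is taken to deliver aryl to the face of the (E)-phosphate that gives the (S) centre and the antipode the (R) centre; if a model coupling shows the opposite sense, the two complexes are exchanged between steps 7 and 8.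

**Route**

Step 1
Reactants: 1 5-bromo-2,3-dihydroxybenzaldehyde
Product: 2 5-bromo-2,3-bis(methoxymethoxy)benzaldehyde
Conditions: NaH (2.4 equiv), MOMCl (2.4 equiv), DMF, 0 °C → rt
Reagents that add atoms: chloromethyl methyl ether (MOMCl), COCCl
Why: Williamson-type O-alkylation of both phenoxides should give the bis-acetal, which is stable to the bases and organometallic reagents used later.

Step 2
Reactants: 2 5-bromo-2,3-bis(methoxymethoxy)benzaldehyde
Product: 4 5-bromo-2,3-bis(methoxymethoxy)phenol, via aryl formate 3 (not isolated)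
Conditions: mCPBA, CH2Cl2, 0 °C → rt; then K2CO3, MeOH, rt
Reagents that add atoms: 3-chloroperbenzoic acid (mCPBA), O=C(OO)c1cccc(Cl)c1
Why: In this Dakin-type Baeyer–Villiger oxidation the electron-rich aryl group should migrate to oxygen, and methanolysis of the formate frees the phenol.

Step 3
Reactants: 4 5-bromo-2,3-bis(methoxymethoxy)phenol; 5 2-fluoro-6-iodobenzaldehyde
Product: 6 2-[5-bromo-2,3-bis(methoxymethoxy)phenoxy]-6-iodobenzaldehyde
Conditions: K2CO3, DMF, 80 °C
Reagents that add atoms: none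
Why: The ortho-formyl group activates the C–F bond for SNAr by the phenoxide (Meisenheimer pathway), while the aryl iodide and bromide are not displaced.

Step 4
Reactants: 6 2-[5-bromo-2,3-bis(methoxymethoxy)phenoxy]-6-iodobenzaldehyde
Product: 8 2-[5-bromo-2,3-bis(methoxymethoxy)phenoxy]-6-iodophenol, via aryl formate 7 (not isolated)
Conditions: mCPBA, CH2Cl2, 0 °C → rt; then K2CO3, MeOH, rt
Reagents that add atoms: 3-chloroperbenzoic acid (mCPBA), O=C(OO)c1cccc(Cl)c1
Why: A second Dakin-type Baeyer–Villiger oxidation, with the ortho-aryloxy group promoting aryl migration, should turn the formyl group into the ring B hydroxyl.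

Step 5
Reactants: 8 2-[5-bromo-2,3-bis(methoxymethoxy)phenoxy]-6-iodophenol
Product: 9 5-bromo-1-[3-iodo-2-(methoxymethoxy)phenoxy]-2,3-bis(methoxymethoxy)benzene
Conditions: NaH, MOMCl, DMF, 0 °C → rt
Reagents that add atoms: chloromethyl methyl ether (MOMCl), COCCl
Why: O-Alkylation of the phenoxide gives a MOM ether that cannot migrate to carbon after ortho-metalation, as a silyl ether could.

Step 6
Reactants: 10 geraniol
Product: 11 geranyl diethyl phosphate
Conditions: ClP(O)(OEt)2, pyridine, CH2Cl2, 0 °C → rt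
Reagents that add atoms: diethyl chlorophosphate, CCOP(=O)(Cl)OCC
Why: Phosphorylation of the primary allylic alcohol gives the γ,γ-disubstituted allylic electrophile without touching the (E) alkene.

Step 7
Reactants: 9 5-bromo-1-[3-iodo-2-(methoxymethoxy)phenoxy]-2,3-bis(methoxymethoxy)benzene; 11 geranyl diethyl phosphate
Product: 14 5-bromo-1-{3-[(3S)-3,7-dimethylocta-1,6-dien-3-yl]-2-(methoxymethoxy)phenoxy}-2,3-bis(methoxymethoxy)benzene, via aryllithium 12 (not isolated), via diethylarylaluminium 13 (not isolated)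
Conditions: n-BuLi (1.0 equiv), THF, −78 °C; Et2AlCl (1.0 equiv), −78 °C → rt; then 11 (2 equiv), CuCl2·2H2O (5 mol %), [(NHC-R)Ag]2 (2.5 mol %), THF, −30 °C
Reagents that add atoms: none
Why: Iodine–lithium exchange is much faster than bromine–lithium exchange and gives the MOM-stabilised ring B aryllithium, and after transmetalation to aluminium a copper-catalysed enantioselective allylic substitution (SN2′) transfers the aryl group to C3 of the (E)-phosphate, the chiral carbene ligand choosing the alkene face and so setting the (S) quaternary centre.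

Step 8
Reactants: 14 5-bromo-1-{3-[(3S)-3,7-dimethylocta-1,6-dien-3-yl]-2-(methoxymethoxy)phenoxy}-2,3-bis(methoxymethoxy)benzene; 11 geranyl diethyl phosphate
Product: 17 5-[(3R)-3,7-dimethylocta-1,6-dien-3-yl]-1-{3-[(3S)-3,7-dimethylocta-1,6-dien-3-yl]-2-(methoxymethoxy)phenoxy}-2,3-bis(methoxymethoxy)benzene, via aryllithium 15 (not isolated), via diethylarylaluminium 16 (not isolated)
Conditions: t-BuLi (2.0 equiv), THF, −78 °C; Et2AlCl (1.0 equiv), −78 °C → rt; then 11 (2 equiv), CuCl2·2H2O (5 mol %), [(NHC-S)Ag]2 (2.5 mol %), THF, −30 °C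
Reagents that add atoms: none
Why: The same copper-catalysed enantioselective SN2′ arylation, now from the unhindered ring A aryl group and with the antipodal ligand, should set the (R) quaternary centre under catalyst control, since the ring B centre is too remote to interfere.

Step 9
Reactants: 17 5-[(3R)-3,7-dimethylocta-1,6-dien-3-yl]-1-{3-[(3S)-3,7-dimethylocta-1,6-dien-3-yl]-2-(methoxymethoxy)phenoxy}-2,3-bis(methoxymethoxy)benzene
Product: 18 5-[(3R)-3,7-dimethylocta-1,6-dien-3-yl]-3-{3-[(3S)-3,7-dimethylocta-1,6-dien-3-yl]-2-hydroxyphenoxy}benzene-1,2-diol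
Conditions: HCl (1.25 M in MeOH), THF, 0 °C → rt, argon
Reagents that add atoms: none
Why: Acid-catalysed transacetalisation to methanol removes the three aryl MOM ethers, and the isolated alkenes, which have no neighbouring nucleophile and are not yet part of a 1,5-diene, should tolerate dilute methanolic HCl at room temperature.

Step 10
Reactants: 18 5-[(3R)-3,7-dimethylocta-1,6-dien-3-yl]-3-{3-[(3S)-3,7-dimethylocta-1,6-dien-3-yl]-2-hydroxyphenoxy}benzene-1,2-diol
Product: 19 tris(tert-butyldimethylsilyl) ether of 18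
Conditions: TBSOTf (4 equiv), 2,6-lutidine (6 equiv), CH2Cl2, 0 °C → rt, argon
Reagents that add atoms: tert-butyldimethylsilyl trifluoromethanesulfonate (TBSOTf), CC(C)(C)[Si](C)(C)OS(=O)(=O)C(F)(F)F
Why: The silyl triflate is reactive enough to silylate also the ring B phenol flanked by the aryloxy group and the quaternary carbon, giving ethers that fluoride removes at the end.

Step 11
Reactants: 19 tris(tert-butyldimethylsilyl) ether of 18
Product: 20 bis-epoxide of 19 (both 6,7-alkenes converted into 3,3-dimethyloxiran-2-yl groups; epimer mixture at the oxirane CH)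
Conditions: mCPBA (2.1 equiv), CH2Cl2, −10 → 0 °C
Reagents that add atoms: 3-chloroperbenzoic acid (mCPBA), O=C(OO)c1cccc(Cl)c1
Why: In this Prilezhaev epoxidation the electron-rich trisubstituted alkenes should react far faster than the two vinyl groups on quaternary carbons.

Step 12
Reactants: 20 bis-epoxide of 19
Product: 21 (4R)-4-{3,4-bis[(tert-butyldimethylsilyl)oxy]-5-[2-[(tert-butyldimethylsilyl)oxy]-3-[(3S)-3-methyl-6-oxohex-1-en-3-yl]phenoxy]phenyl}-4-methylhex-5-enal
Conditions: H5IO6 (2.4 equiv), THF/Et2O, 0 °C, short reaction time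
Reagents that add atoms: none
Why: Periodic acid opens each epoxide at its tertiary carbon and cleaves the resulting glycol (Malaprade-type cleavage) to the aldehyde and acetone, the aldehyde oxygen being the former epoxide oxygen.

Step 13
Reactants: 21 (4R)-4-{3,4-bis[(tert-butyldimethylsilyl)oxy]-5-[2-[(tert-butyldimethylsilyl)oxy]-3-[(3S)-3-methyl-6-oxohex-1-en-3-yl]phenoxy]phenyl}-4-methylhex-5-enal
Product: 22 (4R)-4-{3,4-bis[(tert-butyldimethylsilyl)oxy]-5-[2-[(tert-butyldimethylsilyl)oxy]-3-[(3S)-5-carboxy-3-methylpent-1-en-3-yl]phenoxy]phenyl}-4-methylhex-5-enoic acid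
Conditions: NaClO2, NaH2PO4, 2-methylbut-2-ene (excess), t-BuOH/H2O, 0 °C → rt
Reagents that add atoms: sodium chlorite, [Na+].[O-]Cl=O
Why: The Pinnick oxidation converts both aldehydes into acids under buffered conditions, with the alkene scavenger removing the hypochlorous acid that would otherwise chlorinate the arenes or vinyl groups.

Step 14
Reactants: 23 6-methylhept-5-en-2-one
Product: 25 6-methylhept-5-en-1-yne, via enol phosphate 24 (not isolated)
Conditions: LiN(i-Pr)2 (1.05 equiv), THF, −78 °C; ClP(O)(OEt)2, −78 °C → rt; then LiN(i-Pr)2 (2.3 equiv), THF, −78 °C → rt; H2O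
Reagents that add atoms: none
Why: The kinetic methyl-side enolate is trapped on oxygen and the enol phosphate undergoes base-induced elimination to the acetylide (methyl ketone to terminal alkyne conversion).

Step 15
Reactants: 25 6-methylhept-5-en-1-yne
Product: 27 (1E)-1-iodo-2,6-dimethylhepta-1,5-diene, via alkenylalane 26 (not isolated)
Conditions: Me3Al (2 equiv), Cp2ZrCl2 (0.25 equiv), CH2Cl2, 0 °C → rt; then I2, THF, −30 → 0 °C
Reagents that add atoms: trimethylaluminium, C[Al](C)C; iodine, II
Why: The zirconium-catalysed Negishi carboalumination adds methyl and aluminium syn across the alkyne with aluminium at the terminus, and iodinolysis with retention gives the (E)-iodide.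

Step 16
Reactants: 22 (4R)-4-{3,4-bis[(tert-butyldimethylsilyl)oxy]-5-[2-[(tert-butyldimethylsilyl)oxy]-3-[(3S)-5-carboxy-3-methylpent-1-en-3-yl]phenoxy]phenyl}-4-methylhex-5-enoic acid; 27 (1E)-1-iodo-2,6-dimethylhepta-1,5-diene (two molecules are incorporated per molecule of 22, one on each arm)
Product: 29 1,2-bis[(tert-butyldimethylsilyl)oxy]-3-{2-[(tert-butyldimethylsilyl)oxy]-3-[(3S,6E)-3,7,11-trimethyldodeca-1,6,10-trien-3-yl]phenoxy}-5-[(3R,6E)-3,7,11-trimethyldodeca-1,6,10-trien-3-yl]benzene, via bis(N-acyloxyphthalimide) 28 (not isolated)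
Conditions: N-hydroxyphthalimide (2.2 equiv), DIC (2.2 equiv), 4-(dimethylamino)pyridine (cat.), CH2Cl2, rt; solvent exchange; then 27 (5 equiv, that is 2.5 per arm), NiCl2·6H2O (20 mol %), 2,2′-bipyridine (24 mol %), AgNO3 (0.5 equiv), DMF, Mg anode, reticulated vitreous carbon cathode, constant current, rt
Reagents that add atoms: (1E)-1-iodo-2,6-dimethylhepta-1,5-diene, the second molecule of 27, which supplies the C6′–C12′ unit of the second arm, I/C=C(\C)CCC=C(C)C
Why: Cathodic reduction turns the NiCl2·6H2O/2,2′-bipyridine precatalyst into zerovalent nickel, which inserts into the C–I bond of 27 with retention of the (E) geometry; single-electron reduction of each N-acyloxyphthalimide unit of 28 expels phthalimide anion and CO2 and leaves a primary C5′ radical, which the alkenylnickel species captures, and reductive elimination from trivalent nickel forms the C5′–C6′ bond. The closest known reaction type is the nickel-electrocatalytic decarboxylative alkenylation of redox-active esters of primary acids with (E)-alkenyl iodides, here run on two equivalent arms in one cell, so that each molecule of 22 takes up two molecules of 27 and four electrons and loses two molecules of CO2. No ring is closed and no stereocentre is formed: the two quaternary centres lie two bonds from the radical carbon and carry no hydrogen, so they cannot epimerise, and the C6′=C7′ geometry is that of the iodide. The radical is a 4-pentenyl radical, for which 4-exo and 5-endo closure are slow, and ipso attack on the aryl group would need a four-membered transition state, so capture by nickel should win. The step needs complete conversion of both arms and suppression of reduction to C5′–H or radical dimerisation; excess 27 and the silver deposited on the cathode from AgNO3, which keeps the alkenylnickel concentration high, address this, while the aryl silyl ethers and terminal vinyl groups are inert at the working potential.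

Step 17
Reactants: 29 1,2-bis[(tert-butyldimethylsilyl)oxy]-3-{2-[(tert-butyldimethylsilyl)oxy]-3-[(3S,6E)-3,7,11-trimethyldodeca-1,6,10-trien-3-yl]phenoxy}-5-[(3R,6E)-3,7,11-trimethyldodeca-1,6,10-trien-3-yl]benzene
Product: 30 5-[(3R,6E)-3,7,11-trimethyldodeca-1,6,10-trien-3-yl]-3-{2-hydroxy-3-[(3S,6E)-3,7,11-trimethyldodeca-1,6,10-trien-3-yl]phenoxy}benzene-1,2-diol
Conditions: Bu4NF (3.6 equiv), AcOH (3.6 equiv), THF, 0 °C → rt, degassed, argon
Reagents that add atoms: none
Why: Fluoride cleaves the three aryl Si–O bonds under buffered, non-acidic conditions that leave the 1,5-diene tails and the oxidation-prone catechol untouched.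

**Compound list**

1 | 5-bromo-2,3-dihydroxybenzaldehyde | O=Cc1cc(Br)cc(O)c1O | starting material
2 | 5-bromo-2,3-bis(methoxymethoxy)benzaldehyde | O=Cc1cc(Br)cc(OCOC)c1OCOC | intermediate
3 | 5-bromo-2,3-bis(methoxymethoxy)phenyl formate | O=COc1cc(Br)cc(OCOC)c1OCOC | intermediate
4 | 5-bromo-2,3-bis(methoxymethoxy)phenol | Oc1cc(Br)cc(OCOC)c1OCOC | intermediate
5 | 2-fluoro-6-iodobenzaldehyde | O=Cc1c(F)cccc1I | starting material
6 | 2-[5-bromo-2,3-bis(methoxymethoxy)phenoxy]-6-iodobenzaldehyde | O=Cc1c(I)cccc1Oc1cc(Br)cc(OCOC)c1OCOC | intermediate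
7 | 2-[5-bromo-2,3-bis(methoxymethoxy)phenoxy]-6-iodophenyl formate | O=COc1c(I)cccc1Oc1cc(Br)cc(OCOC)c1OCOC | intermediate
8 | 2-[5-bromo-2,3-bis(methoxymethoxy)phenoxy]-6-iodophenol | Oc1c(I)cccc1Oc1cc(Br)cc(OCOC)c1OCOC | intermediate
9 | 5-bromo-1-[3-iodo-2-(methoxymethoxy)phenoxy]-2,3-bis(methoxymethoxy)benzene | COCOc1c(I)cccc1Oc1cc(Br)cc(OCOC)c1OCOC | intermediate
10 | geraniol, (2E)-3,7-dimethylocta-2,6-dien-1-ol | OC/C=C(\C)CCC=C(C)C | starting material
11 | geranyl diethyl phosphate, diethyl (2E)-3,7-dimethylocta-2,6-dien-1-yl phosphate | CCOP(=O)(OCC)OC/C=C(\C)CCC=C(C)C | intermediate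
12 | {3-[5-bromo-2,3-bis(methoxymethoxy)phenoxy]-2-(methoxymethoxy)phenyl}lithium (ring B aryllithium) | [Li]c1cccc(Oc2cc(Br)cc(OCOC)c2OCOC)c1OCOC | intermediate
13 | diethyl{3-[5-bromo-2,3-bis(methoxymethoxy)phenoxy]-2-(methoxymethoxy)phenyl}aluminium | CC[Al](CC)c1cccc(Oc2cc(Br)cc(OCOC)c2OCOC)c1OCOC | intermediate
14 | 5-bromo-1-{3-[(3S)-3,7-dimethylocta-1,6-dien-3-yl]-2-(methoxymethoxy)phenoxy}-2,3-bis(methoxymethoxy)benzene | Brc1cc(OCOC)c(OCOC)c(Oc2cccc([C@](C)(C=C)CCC=C(C)C)c2OCOC)c1 | intermediate
15 | ring A aryllithium from 14 (lithium in place of bromine) | [Li]c1cc(OCOC)c(OCOC)c(Oc2cccc([C@](C)(C=C)CCC=C(C)C)c2OCOC)c1 | intermediate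
16 | ring A diethylarylaluminium from 15 | CC[Al](CC)c1cc(OCOC)c(OCOC)c(Oc2cccc([C@](C)(C=C)CCC=C(C)C)c2OCOC)c1 | intermediate
17 | 5-[(3R)-3,7-dimethylocta-1,6-dien-3-yl]-1-{3-[(3S)-3,7-dimethylocta-1,6-dien-3-yl]-2-(methoxymethoxy)phenoxy}-2,3-bis(methoxymethoxy)benzene | C=C[C@@](C)(CCC=C(C)C)c1cc(OCOC)c(OCOC)c(Oc2cccc([C@](C)(C=C)CCC=C(C)C)c2OCOC)c1 | intermediate
18 | 5-[(3R)-3,7-dimethylocta-1,6-dien-3-yl]-3-{3-[(3S)-3,7-dimethylocta-1,6-dien-3-yl]-2-hydroxyphenoxy}benzene-1,2-diol | C=C[C@@](C)(CCC=C(C)C)c1cc(O)c(O)c(Oc2cccc([C@](C)(C=C)CCC=C(C)C)c2O)c1 | intermediate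
19 | 1,2-bis[(tert-butyldimethylsilyl)oxy]-3-{2-[(tert-butyldimethylsilyl)oxy]-3-[(3S)-3,7-dimethylocta-1,6-dien-3-yl]phenoxy}-5-[(3R)-3,7-dimethylocta-1,6-dien-3-yl]benzene | C=C[C@@](C)(CCC=C(C)C)c1cc(O[Si](C)(C)C(C)(C)C)c(O[Si](C)(C)C(C)(C)C)c(Oc2cccc([C@](C)(C=C)CCC=C(C)C)c2O[Si](C)(C)C(C)(C)C)c1 | intermediate
20 | bis-epoxide of 19 (each 6,7-alkene as a 3,3-dimethyloxiran-2-yl group, epimer mixture at the oxirane CH; ring A centre R, ring B centre S) | C=C[C@@](C)(CCC1OC1(C)C)c1cc(O[Si](C)(C)C(C)(C)C)c(O[Si](C)(C)C(C)(C)C)c(Oc2cccc([C@](C)(C=C)CCC3OC3(C)C)c2O[Si](C)(C)C(C)(C)C)c1 | intermediate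
21 | (4R)-4-{3,4-bis[(tert-butyldimethylsilyl)oxy]-5-[2-[(tert-butyldimethylsilyl)oxy]-3-[(3S)-3-methyl-6-oxohex-1-en-3-yl]phenoxy]phenyl}-4-methylhex-5-enal | C=C[C@@](C)(CCC=O)c1cc(O[Si](C)(C)C(C)(C)C)c(O[Si](C)(C)C(C)(C)C)c(Oc2cccc([C@](C)(C=C)CCC=O)c2O[Si](C)(C)C(C)(C)C)c1 | intermediate
22 | (4R)-4-{3,4-bis[(tert-butyldimethylsilyl)oxy]-5-[2-[(tert-butyldimethylsilyl)oxy]-3-[(3S)-5-carboxy-3-methylpent-1-en-3-yl]phenoxy]phenyl}-4-methylhex-5-enoic acid | C=C[C@@](C)(CCC(=O)O)c1cc(O[Si](C)(C)C(C)(C)C)c(O[Si](C)(C)C(C)(C)C)c(Oc2cccc([C@](C)(C=C)CCC(=O)O)c2O[Si](C)(C)C(C)(C)C)c1 | intermediate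
23 | 6-methylhept-5-en-2-one | CC(=O)CCC=C(C)C | starting material
24 | diethyl 6-methylhepta-1,5-dien-2-yl phosphate | C=C(CCC=C(C)C)OP(=O)(OCC)OCC | intermediate
25 | 6-methylhept-5-en-1-yne | C#CCCC=C(C)C | intermediate
26 | [(1E)-2,6-dimethylhepta-1,5-dien-1-yl]dimethylaluminium | C[Al](C)/C=C(\C)CCC=C(C)C | intermediate
27 | (1E)-1-iodo-2,6-dimethylhepta-1,5-diene | I/C=C(\C)CCC=C(C)C | intermediate
28 | bis(1,3-dioxoisoindolin-2-yl) diester of 22 | C=C[C@@](C)(CCC(=O)ON1C(=O)c2ccccc2C1=O)c1cc(O[Si](C)(C)C(C)(C)C)c(O[Si](C)(C)C(C)(C)C)c(Oc2cccc([C@](C)(C=C)CCC(=O)ON3C(=O)c4ccccc4C3=O)c2O[Si](C)(C)C(C)(C)C)c1 | intermediate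
29 | 1,2-bis[(tert-butyldimethylsilyl)oxy]-3-{2-[(tert-butyldimethylsilyl)oxy]-3-[(3S,6E)-3,7,11-trimethyldodeca-1,6,10-trien-3-yl]phenoxy}-5-[(3R,6E)-3,7,11-trimethyldodeca-1,6,10-trien-3-yl]benzene | C=C[C@@](C)(CC/C=C(\C)CCC=C(C)C)c1cc(O[Si](C)(C)C(C)(C)C)c(O[Si](C)(C)C(C)(C)C)c(Oc2cccc([C@](C)(C=C)CC/C=C(\C)CCC=C(C)C)c2O[Si](C)(C)C(C)(C)C)c1 | intermediate
30 | 5-[(3R,6E)-3,7,11-trimethyldodeca-1,6,10-trien-3-yl]-3-{2-hydroxy-3-[(3S,6E)-3,7,11-trimethyldodeca-1,6,10-trien-3-yl]phenoxy}benzene-1,2-diol (CNP0325484.1) | C=C[C@@](C)(CC/C=C(\C)CCC=C(C)C)c1cc(O)c(O)c(Oc2cccc([C@](C)(C=C)CC/C=C(\C)CCC=C(C)C)c2O)c1 | target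

**Totals**

Total step count: 17. Longest linear sequence: 14 steps (steps 1–5, 7–13, 16, 17, from compound 1 to compound 30).

**Steps most likely to fail**

1. Step 16. The two-fold coupling may stop after one arm has reacted, the C5′ radicals may be reduced to C5′–H or dimerise before nickel captures them, or the iodide may be consumed by homocoupling. Fallback: the C5′–C6′ bonds are made by a two-electron Negishi coupling. Setting out from diacid 22, DCC-mediated esterification with 1-hydroxypyridine-2(1H)-thione (CH2Cl2, dark) would give the bis(thiohydroxamate) ester F1. Photolysis with a tungsten lamp in the presence of CHI3 (Barton iododecarboxylation) would give the bis(primary iodide) F2. Zinc insertion (Zn dust, LiCl, THF) would give the bis(alkylzinc iodide) F3, and coupling with two equivalents of iodide 27 under the zerovalent palladium catalyst Pd(PPh3)4 in THF returns to the route at 29.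

2. Step 7. Chelation of aluminium by the ortho MOM group and the congestion of forming a quaternary centre next to an ortho substituent may slow aryl transfer and erode SN2′ and facial selectivity. Fallback: the roles of the partners are reversed. Setting out from 9, a Stille coupling at the C–I bond (the C–Br bond is left) with (2E)-3-(tributylstannyl)but-2-en-1-ol [Pd(PPh3)4, CuI (cat.), DMF] would give allylic alcohol F4. ClP(O)(OEt)2 and pyridine would give allylic phosphate F5. Copper-catalysed enantioselective allylic alkylation with bis(4-methylpent-3-enyl)zinc [CuCl2·2H2O and whichever of [(NHC-S)Ag]2 or [(NHC-R)Ag]2 gives the (S) centre, THF, −15 °C] places the homoprenyl group on the aryl-bearing carbon and returns to the route at 14.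

3. Step 12. The aryl silyl ethers may be lost in the acidic oxidant, after which the freed catechol would be oxidised to a quinone. Fallback: the glycol route, which replaces steps 11 and 12. Setting out from 19, Upjohn dihydroxylation [K2OsO2(OH)4 (cat.), N-methylmorpholine N-oxide, acetone/H2O, 0 °C], which in linalool-type dienes takes place at the trisubstituted alkene and not at the hindered vinyl group, would give tetraol F6. NaIO4 in THF/pH 7 buffer cleaves both glycols and returns to the route at 21.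

**Further compounds**

F1 | step 16 | bis(2-thioxopyridin-1(2H)-yl) diester of 22 (bis Barton ester; ring A centre R, ring B centre S) | C=C[C@@](C)(CCC(=O)On1ccccc1=S)c1cc(O[Si](C)(C)C(C)(C)C)c(O[Si](C)(C)C(C)(C)C)c(Oc2cccc([C@](C)(C=C)CCC(=O)On3ccccc3=S)c2O[Si](C)(C)C(C)(C)C)c1
F2 | step 16 | bis(primary iodide): each quaternary carbon bearing methyl, vinyl and 2-iodoethyl (ring A centre R, ring B centre S), three TBS ethers | C=C[C@@](C)(CCI)c1cc(O[Si](C)(C)C(C)(C)C)c(O[Si](C)(C)C(C)(C)C)c(Oc2cccc([C@](C)(C=C)CCI)c2O[Si](C)(C)C(C)(C)C)c1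
F3 | step 16 | bis(alkylzinc iodide) from F2 | C=C[C@@](C)(CC[Zn]I)c1cc(O[Si](C)(C)C(C)(C)C)c(O[Si](C)(C)C(C)(C)C)c(Oc2cccc([C@](C)(C=C)CC[Zn]I)c2O[Si](C)(C)C(C)(C)C)c1
F4 | step 7 | (2E)-3-{3-[5-bromo-2,3-bis(methoxymethoxy)phenoxy]-2-(methoxymethoxy)phenyl}but-2-en-1-ol | OC/C=C(\C)c1cccc(Oc2cc(Br)cc(OCOC)c2OCOC)c1OCOC
F5 | step 7 | diethyl (2E)-3-{3-[5-bromo-2,3-bis(methoxymethoxy)phenoxy]-2-(methoxymethoxy)phenyl}but-2-en-1-yl phosphate | CCOP(=O)(OCC)OC/C=C(\C)c1cccc(Oc2cc(Br)cc(OCOC)c2OCOC)c1OCOC
F6 | step 12 | tetraol: 19 with both 6,7-alkenes dihydroxylated (epimer mixture at the secondary carbinol carbons) | C=C[C@@](C)(CCC(O)C(C)(C)O)c1cc(O[Si](C)(C)C(C)(C)C)c(O[Si](C)(C)C(C)(C)C)c(Oc2cccc([C@](C)(C=C)CCC(O)C(C)(C)O)c2O[Si](C)(C)C(C)(C)C)c1
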